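**Retrosynthetic overview**
1. Target 15 (GA17) ⇐ oxidative cleavage of the C19–C20 bond of bridged ketone 12 (C4–C19(=O)–C20H2–C10), both carbons ending as CO2H, plus hydrolysis of the C7 ester.
2. 12 ⇐ reductive opening of the C20–C1 cyclopropane bond and C3 deoxygenation of cyclopropyl ketone 9.
3. 9 ⇐ key step: visible-light, triplet-sensitised intramolecular cyclopropanation of C19 diazoketone 8 onto C1=C10, which forms C10–C20 and sets the quaternary C10 centre from the α face.
4. 8 ⇐ Δ1(10) 19-acid 4 ⇐ Pd(PPh3)4/Bu3SnH opening of the allylic lactone of ester 2 ⇐ gibberellic acid 1.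
5. Ring order: rings A–D and stereocentres C4, C5, C6, C8, C9, C13 are bought with 1; only a temporary cyclopropane/cyclopentanone pair is built (step 4) and opened again (steps 6 and 7).

Assumption: gibberellic acid (GA3, fermentation product, natural enantiomer) is the purchased starting material; GA17 is the usual shorthand for the target gibberellin of the task; gibberellin numbering (C1–C20) is used throughout and α means the face that carries C19.

Step 1
Reactants: 1 gibberellic acid (GA3)
Product: 2 gibberellic acid methyl ester
Conditions: TMSCHN2 (1.2 equiv), MeOH/PhMe 1:4, 0 °C, 30 min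
Reagents that add atoms: trimethylsilyldiazomethane, C[Si](C)(C)C=[N+]=[N-]
Why: Diazoalkane O-methylation of the only free acid (C7) under neutral conditions leaves the sensitive allylic lactone and both hydroxyls untouched and differentiates C7 from C19, with no stereocentre affected.

Step 2
Reactants: 2 gibberellic acid methyl ester
Product: 4 3β,13-dihydroxy-20-norgibberella-1(10),16-diene-7,19-dioic acid 7-methyl ester, via tributylstannyl ester 3 (not isolated)
Conditions: Pd(PPh3)4 (5 mol %), Bu3SnH (1.3 equiv, slow addition), THF, 25 °C; then AcOH, pH 4 buffer work-up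
Reagents that add atoms: none
Why: Tsuji–Trost ionisation of the strained tertiary allylic lactone by zerovalent palladium (anti to the carboxylate) gives a C10–C1–C2 π-allyl complex of divalent palladium, and hydride relayed from tin through palladium goes to the less substituted terminus C2 (hydrostannolytic allylic reduction), leaving the trisubstituted C1=C10 alkene and freeing C19 as its tin carboxylate; C10 becomes sp2 and no other stereocentre is touched.

Step 3
Reactants: 4 3β,13-dihydroxy-20-norgibberella-1(10),16-diene-7,19-dioic acid 7-methyl ester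
Product: 8 C19 diazomethyl ketone diol, via tris-TMS derivative 5 (not isolated), via acid chloride 6 (not isolated), via bis-TMS diazoketone 7 (not isolated)
Conditions: TMSCl (4 equiv), Et3N (4.5 equiv), DMAP (cat.), CH2Cl2, 25 °C, filter, evaporate; (COCl)2 (1.1 equiv), DMF (cat.), CH2Cl2, 0 °C, evaporate; CH2N2 (1.5 equiv), Et3N (1.2 equiv), Et2O, 0 → 25 °C; K2CO3 (0.2 equiv), MeOH, 0 °C
Reagents that add atoms: diazomethane, C=[N+]=[N-]
Why: Transient silylation masks both hydroxyls and turns the hindered C19 acid into a silyl ester that oxalyl chloride/DMF converts to the acid chloride without HCl (which would relactonise the Δ1(10) acid), and Newman–Beal acylation of diazomethane (first stage of an Arndt–Eistert sequence, no α-hydrogen so no ketene) gives the diazoketone after methanolysis of the silyl ethers, with no stereocentre involved.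

Step 4
Reactants: 8 C19 diazomethyl ketone diol
Product: 9 cyclopropyl ketone diol
Conditions: thioxanthone (10 mol %), 405 nm LEDs, degassed PhCF3 (0.005 M), 20 °C
Reagents that add atoms: none
Why: Proposed new method: triplet energy transfer from photoexcited thioxanthone (triplet energy about 65 kcal/mol, the diazoketone being nearly transparent at 405 nm) to the α-diazoketone expels dinitrogen to give the triplet α-keto carbene, which cannot take the singlet-manifold Wolff rearrangement and adds stepwise to the C1=C10 alkene held 1,3-diaxial to the C19 tether, so that either first bond (C20–C10 or C20–C1) leads through a triplet 1,3-biradical to the same cyclopropane after intersystem crossing, and because the axial C4–C19 tether reaches only the α face (the 3β-hydroxyl lying trans to it and out of reach) the quaternary C10 centre (C20 α, cis to C19) and C1 are set by the bought C4 centre; the closest known reactions are benzophenone-sensitised ultraviolet decomposition of diazoketones giving intermolecular cyclopropanes, Cu(acac)2-catalysed intramolecular cyclopropanation of cyclohex-3-enyl diazomethyl ketones to tricyclo[3.2.1.0(2,7)]octan-6-ones, and visible-light energy-transfer activation of aryldiazoacetates.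

Step 5
Reactants: 9 cyclopropyl ketone diol
Product: 10 3-O-(imidazol-1-ylthiocarbonyl) cyclopropyl ketone
Conditions: 1,1′-thiocarbonyldiimidazole (2 equiv), DMAP (0.2 equiv), ClCH2CH2Cl, 70 °C
Reagents that add atoms: 1,1′-thiocarbonyldiimidazole, S=C(n1ccnc1)n1ccnc1
Why: Thioacylation of the secondary 3β-hydroxyl sets up a Barton–McCombie deoxygenation while the tertiary bridgehead 13-hydroxyl does not react, and no stereocentre changes.

Step 6
Reactants: 10 3-O-(imidazol-1-ylthiocarbonyl) cyclopropyl ketone
Product: 12 bridged C19 ketone methyl ester, via tributyltin enolate 11 (not isolated)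
Conditions: Bu3SnH (5 equiv, 0.5 M), AIBN (0.3 equiv, portionwise), PhH, 80 °C; then AcOH
Reagents that add atoms: none
Why: One tin hydride radical chain does two jobs, Barton–McCombie deoxygenation at C3 and O-stannyl ketyl fragmentation of the cyclopropyl ketone, in which the C20–C1 bond (best aligned with the carbonyl π system, C20–C10 lying in the cyclopentanone plane) breaks and the C1 radical is quenched by the concentrated hydride to give the bicyclo[3.2.1]octan-6-one tin enolate that acetic acid protonates, C10 keeping the configuration set in step 4.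

Step 7
Reactants: 12 bridged C19 ketone methyl ester
Product: 15 target gibberellin GA17, via keto acid 13 (not isolated), via diketo acid 14 (not isolated)
Conditions: KOtBu (8 equiv), H2O (2 equiv), THF, 25 °C, argon; then t-BuOH, 18-crown-6 (cat.), O2 (1 atm), 25 °C; then 30 % aq H2O2, 0 °C; then cold 1 M HCl to pH 3
Reagents that add atoms: water, O; dioxygen, O=O; hydrogen peroxide, OO
Why: Anhydrous hydroxide (Gassman ester cleavage) removes the hindered methyl ester so that C6 can no longer enolise, the potassium enolate of the only enolisable position C20 is autoxidised to the non-enolisable 19,20-dione, and alkaline hydrogen peroxide cleaves this α-diketone (as in camphorquinone to camphoric acid) to the 19,20-diacid, with C4 and C10 quaternary and C6 staying in its more stable natural configuration so that no stereocentre is altered.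

**Compound list**
1 | gibberellic acid (GA3): 3β,13-dihydroxy, C1=C2 and C16=C17 alkenes, 19,10-lactone on the α face, C7 acid | C=C1C[C@]23C[C@@]1(O)CC[C@H]2[C@]12C=C[C@H](O)[C@@](C)(C(=O)O2)[C@H]1[C@@H]3C(=O)O | starting material
2 | gibberellic acid methyl ester (C7 CO2Me) | C=C1C[C@]23C[C@@]1(O)CC[C@H]2[C@]12C=C[C@H](O)[C@@](C)(C(=O)O2)[C@H]1[C@@H]3C(=O)OC | intermediate
3 | tributylstannyl 19-carboxylate of 4 | C=C1C[C@]23C[C@@]1(O)CC[C@H]2C1=CC[C@H](O)[C@@](C)(C(=O)O[Sn](CCCC)(CCCC)CCCC)[C@H]1[C@@H]3C(=O)OC | intermediate
4 | 3β,13-dihydroxy-20-norgibberella-1(10),16-diene-7,19-dioic acid 7-methyl ester (free C19 acid, C1=C10 alkene) | C=C1C[C@]23C[C@@]1(O)CC[C@H]2C1=CC[C@H](O)[C@@](C)(C(=O)O)[C@H]1[C@@H]3C(=O)OC | intermediate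
5 | tris-TMS derivative of 4 (3-O-TMS, 13-O-TMS, C19 TMS ester) | C=C1C[C@]23C[C@@]1(O[Si](C)(C)C)CC[C@H]2C1=CC[C@H](O[Si](C)(C)C)[C@@](C)(C(=O)O[Si](C)(C)C)[C@H]1[C@@H]3C(=O)OC | intermediate
6 | C19 acid chloride of 3,13-bis-O-TMS 4 | C=C1C[C@]23C[C@@]1(O[Si](C)(C)C)CC[C@H]2C1=CC[C@H](O[Si](C)(C)C)[C@@](C)(C(=O)Cl)[C@H]1[C@@H]3C(=O)OC | intermediate
7 | 3,13-bis-O-TMS C19 diazomethyl ketone | C=C1C[C@]23C[C@@]1(O[Si](C)(C)C)CC[C@H]2C1=CC[C@H](O[Si](C)(C)C)[C@@](C)(C(=O)C=[N+]=[N-])[C@H]1[C@@H]3C(=O)OC | intermediate
8 | C19 diazomethyl ketone diol (C4–CO–CH=N2; 3β,13-diol; C1=C10 and C16=C17 alkenes; C7 CO2Me) | C=C1C[C@]23C[C@@]1(O)CC[C@H]2C1=CC[C@H](O)[C@@](C)(C(=O)C=[N+]=[N-])[C@H]1[C@@H]3C(=O)OC | intermediate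
9 | cyclopropyl ketone diol (C20H bonded to C19 carbonyl, C10 and C1, cyclopropane on the α face; 3β,13-diol; C7 CO2Me) | C=C1C[C@]23C[C@@]1(O)CC[C@H]2[C@]14[C@@H]5C[C@H](O)[C@@](C)(C(=O)[C@H]45)[C@H]1[C@@H]3C(=O)OC | intermediate
10 | 3-O-(imidazol-1-ylthiocarbonyl) cyclopropyl ketone | C=C1C[C@]23C[C@@]1(O)CC[C@H]2[C@]14[C@@H]5C[C@H](OC(=S)n6ccnc6)[C@@](C)(C(=O)[C@H]45)[C@H]1[C@@H]3C(=O)OC | intermediate
11 | tributyltin enolate of 12 (C19(OSnBu3)=C20H) | C=C1C[C@]23C[C@@]1(O)CC[C@H]2[C@]14CCC[C@@](C)(C(O[Sn](CCCC)(CCCC)CCCC)=C4)[C@H]1[C@@H]3C(=O)OC | intermediate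
12 | bridged C19 ketone methyl ester (C4–C19(=O)–C20H2–C10 with C20 α; ring A saturated; 13-OH; C16=C17; C7 CO2Me) | C=C1C[C@]23C[C@@]1(O)CC[C@H]2[C@]14CCC[C@@](C)(C(=O)C4)[C@H]1[C@@H]3C(=O)OC | intermediate
13 | keto acid (C7 acid of 12) | C=C1C[C@]23C[C@@]1(O)CC[C@H]2[C@]14CCC[C@@](C)(C(=O)C4)[C@H]1[C@@H]3C(=O)O | intermediate
14 | diketo acid (19,20-dione of 13) | C=C1C[C@]23C[C@@]1(O)CC[C@H]2[C@]14CCC[C@@](C)(C(=O)C4=O)[C@H]1[C@@H]3C(=O)O | intermediate
15 | target gibberellin GA17 (13-hydroxy-16-ene-7,19,20-triacid of the C20 gibberellin series) | C=C1C[C@]23C[C@@]1(O)CC[C@H]2[C@]1(C(=O)O)CCC[C@@](C)(C(=O)O)[C@H]1[C@@H]3C(=O)O | target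

**Step count and risks**
Total step count: 7. Longest linear sequence: 7 steps (1 → 15, fully linear).

Step 4 (the proposed new step). The risk is that the triplet carbene crosses to the singlet and undergoes Wolff rearrangement, or abstracts hydrogen from C2 or C6. The fallback sets out from 8 and returns at 9 and uses known chemistry. It is the carbenoid intramolecular cyclopropanation with Cu(acac)2: slow addition of 8 to Cu(acac)2 (5 mol %) in refluxing benzene, as used to make tricyclo[3.2.1.0(2,7)]octan-6-ones from cyclohex-3-enyl diazomethyl ketones. The same α-face tether control applies, and the 3β-hydroxyl, trans to the tether, cannot reach the carbenoid. New compounds on the way: none F0.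

Step 2. The risk is that hydride is delivered to C10 (giving the C1=C2 isomer with 10-H) or that the hindered lactone ionises sluggishly. The fallback sets out from 1 and returns at 4, replacing the Pd(PPh3)4-catalysed reduction by a dissolving-metal reduction on the free acid. Li in liquid NH3/THF at −78 °C with NH4Cl quench cleaves the allylic C10–O bond, and kinetic protonation of the allyl anion at the less substituted C2 gives 3β,13-dihydroxy-20-norgibberella-1(10),16-diene-7,19-dioic acid F1. Selective esterification of the less hindered C7 acid (MeOH 1.1 equiv, EDC·HCl, DMAP cat., CH2Cl2, 0 °C; the tertiary axial C19 acid stays free) then gives 4.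

Step 6. The risk is that stannyl ketyl formation from an unactivated ketone is slow, or that reversible ring opening leaks to the bicyclo[2.2.2] isomer by C20–C10 cleavage. The fallback sets out from 10 and returns at 12, separating the two reductions and switching the ring opening to an electron-transfer reagent. Bu3SnH (1.3 equiv), AIBN, PhMe, 80 °C, 1 h performs only the Barton–McCombie deoxygenation and gives 3-deoxy cyclopropyl ketone F2. SmI2 (2.5 equiv), HMPA, t-BuOH, THF, −78 → 0 °C then opens the C20–C1 bond through the ketyl radical anion under stereoelectronic control and gives 12 after protonation.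

Further compounds
F1 | step 2 | 3β,13-dihydroxy-20-norgibberella-1(10),16-diene-7,19-dioic acid | C=C1C[C@]23C[C@@]1(O)CC[C@H]2C1=CC[C@H](O)[C@@](C)(C(=O)O)[C@H]1[C@@H]3C(=O)O
F0 | step 4 | none | none
F2 | step 6 | 3-deoxy cyclopropyl ketone | C=C1C[C@]23C[C@@]1(O)CC[C@H]2[C@]14[C@@H]5CC[C@@](C)(C(=O)[C@H]45)[C@H]1[C@@H]3C(=O)OC
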